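**Plan**
1. Retrosynthesis: remove two silyl groups, return C4=O to a C4 methyl ether, then cut ring C at O1-C2 and C3-C4 in one oxa-[4+2] disconnection. The C8-prenyl, 7-O-methyl and C1'-vinyl bonds and the pyran ring D are cut afterwards.
2. Enabling feature: ring B has a free hydroxyl at C2', ortho to the C1'-C2 bond. C2=C3 can therefore arrive as an ortho-hydroxystyrene that hydrogen-bonds to a chiral acid, and O1-C8a-C4a-C4 of rings A and C is the heterodiene of an ortho-quinone methide.
3. Forward: ring A is bought and decorated (O-methyl, C-prenyl, 5-O-silyl). Ring D is built on ring B (chromanone, then chromene) and the vinyl group is attached. Ring C closes last and joins the two halves.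
4. Stereochemistry: C2, the only stereocentre of the target, is set by the chiral phosphoric acid in the cycloaddition. C4 is transient and is erased on oxidation.
5. Safeguard: the 2'-hydroxyl is silylated directly after the cycloaddition, so the later ionisation at C4 cannot be intercepted across the ring. Every step after ketone formation is neutral or weakly acidic, which protects C2.

Key step: step 7

Assumption: the sense of induction of the phosphoric acid in step 7 cannot be derived with certainty. The (R)-acid is written, and its mirror image would be used if the adduct proves to be 2R.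

Step 1
Reactants: 1 2,4,6-trihydroxybenzaldehyde
Product: 2 2,6-dihydroxy-4-methoxybenzaldehyde
Conditions: Me2SO4 (1.0 equiv), K2CO3 (1.0 equiv), acetone, rt
Reagents that add atoms: dimethyl sulfate, COS(=O)(=O)OC
Why: Williamson-type O-methylation should pick the 4-OH, which is para to the formyl group, the most acidic and not engaged in a hydrogen bond to C=O, so one equivalent of reagent should stop at the symmetrical monoether.

Step 2
Reactants: 2 2,6-dihydroxy-4-methoxybenzaldehyde; 3 prenyl bromide (1-bromo-3-methylbut-2-ene)
Product: 4 2,6-dihydroxy-4-methoxy-3-(3-methylbut-2-enyl)benzaldehyde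
Conditions: KOH (1.0 equiv), H2O/MeOH, 0 °C to rt
Reagents that add atoms: none
Why: C-allylation of an ambident phloroglucinol-type phenoxide in a protic medium is the classical direct C-prenylation, and because C3 and C5 of 2 are equivalent only one mono-C-prenyl isomer can form.

Step 3
Reactants: 4 2,6-dihydroxy-4-methoxy-3-(3-methylbut-2-enyl)benzaldehyde
Product: 5 6-(tert-butyldimethylsilyloxy)-2-hydroxy-4-methoxy-3-(3-methylbut-2-enyl)benzaldehyde
Conditions: TBSCl (1.05 equiv), imidazole, DMF, 0 °C
Reagents that add atoms: tert-butyldimethylsilyl chloride, CC(C)(C)[Si](C)(C)Cl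
Why: Imidazole-promoted silylation with a bulky chloride should take the 6-OH, which has only H-5 beside it, while the 2-OH is wedged between formyl and prenyl, stays chelated to C=O and resists a second silylation.

Step 4
Reactants: 6 4-bromoresorcinol; 7 3-methylbut-2-enoic acid
Product: 9 6-bromo-7-hydroxy-2,2-dimethylchroman-4-one, via aryl enone 8 (not isolated)
Conditions: P2O5/MeSO3H (1:10 w/w), 70 °C
Reagents that add atoms: none
Why: Friedel-Crafts acylation occurs at the free carbon para to one hydroxyl and ortho to the other (bromine blocks its counterpart), and 6-endo-trig oxa-Michael closure of 8 then gives the linear chromanone, as in the standard 2,2-dimethylchromanone synthesis.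

Step 5
Reactants: 9 6-bromo-7-hydroxy-2,2-dimethylchroman-4-one
Product: 11 6-bromo-2,2-dimethyl-2H-chromen-7-ol, via chroman-4-ol 10 (not isolated)
Conditions: NaBH4, THF/MeOH, 0 °C to rt; then 4 M aq. HCl, THF, rt
Reagents that add atoms: none
Why: Borohydride reduction followed by E1 dehydration is the usual chromanone-to-chromene sequence, and the benzylic cation is stabilised by the para 7-OH and the ortho ring oxygen, so dilute acid suffices.

Step 6
Reactants: 11 6-bromo-2,2-dimethyl-2H-chromen-7-ol
Product: 12 2,2-dimethyl-6-vinyl-2H-chromen-7-ol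
Conditions: vinylboronic acid pinacol ester (1.5 equiv), PdCl2(dppf) (5 mol %), K2CO3 (3 equiv), 1,4-dioxane/H2O, 80 °C, trace BHT
Reagents that add atoms: vinylboronic acid pinacol ester, C=CB1OC(C)(C)C(C)(C)O1
Why: In this Suzuki-Miyaura vinylation the C6-Br bond is the only site for oxidative addition of zerovalent palladium and the phenol is carried as its phenoxide, so no protecting group is needed; 12 is used promptly because it is an electron-rich styrene.

Step 7
Reactants: 5 6-(tert-butyldimethylsilyloxy)-2-hydroxy-4-methoxy-3-(3-methylbut-2-enyl)benzaldehyde; 12 2,2-dimethyl-6-vinyl-2H-chromen-7-ol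
Product: 15 (2S,4S)-5-(tert-butyldimethylsilyloxy)-2-(7-hydroxy-2,2-dimethyl-2H-chromen-6-yl)-4,7-dimethoxy-8-(3-methylbut-2-enyl)chromane (2,4-cis), via dimethyl acetal 13 (not isolated), via 4-methoxy ortho-quinone methide 14 (not isolated)
Conditions: 5, HC(OMe)3 (3 equiv), (R)-3,3'-bis(2,4,6-triisopropylphenyl)-1,1'-binaphthalene-2,2'-diyl hydrogen phosphate (10 mol %), 4 Å molecular sieves, toluene, rt, 2 h; then -30 °C, 12 added slowly; Et3N quench
Reagents that add atoms: trimethyl orthoformate, COC(OC)OC
Why: Proposed new method: the acid first catalyses acetalisation of 5 by the orthoformate to 13, then expels one methanol to leave the phosphate-bound quinone methide 14 (its protonated form is the aryl oxocarbenium ion), whose electrophilic C4 is attacked by the CH2 terminus of 12 while O1 bonds to the benzylic carbon, where the developing charge is carried by O2' and O4'. The nearest known reactions are chiral phosphoric acid [4+2] additions of ortho-quinone methides from ortho-hydroxybenzyl alcohols to ortho-hydroxystyrenes, and the racemic acid-promoted condensation of salicylaldehydes, trimethyl orthoformate and styrenes to 4-methoxyflavans; the new element is enantiocontrol over an alkoxy-substituted quinone methide. Ring C closes in cycloaddition mode, an inverse-demand oxa-[4+2] of O1-C8a-C4a-C4 with C3=C2 in which C3-C4 bonding runs ahead of O1-C2 bonding (in the stepwise limit, a 6-exo-trig capture of the ring B benzylic cation by O1). C2 is set by the catalyst, which holds 14 through P-OH···O1 and the styrene through O2'-H···O=P so that one vinyl face is exposed inside the pocket of the 3,3'-aryl groups, and C4 follows from endo approach of ring B to the E-configured methoxymethylidene unit, which places 4-OMe cis to the 2-aryl group. The step needs reaction at the vinyl group and not at the pyran or prenyl alkene, which is secured by the hydrogen-bond anchor next to the vinyl group, by its open CH2 terminus (the nucleophilic pyran carbon is neopentyl-like, the prenyl alkene has no aryl donor) and by the polarity match that fixes C3-to-C4 and O1-to-C2 bonding. Low temperature, slow addition and the amine quench should keep 15 from ionising again at C4, and any 2,4-trans isomer is removed by chromatography on Et3N-deactivated silica before C4 is erased, since it could carry the opposite C2 configuration.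

Step 8
Reactants: 15 (2S,4S)-cis-4-methoxyflavan with free 2'-OH
Product: 16 (2S,4S)-5-(tert-butyldimethylsilyloxy)-2-[7-(tert-butyldimethylsilyloxy)-2,2-dimethyl-2H-chromen-6-yl]-4,7-dimethoxy-8-(3-methylbut-2-enyl)chromane
Conditions: TBSCl, imidazole, DMF, rt
Reagents that add atoms: tert-butyldimethylsilyl chloride, CC(C)(C)[Si](C)(C)Cl
Why: Standard phenol silylation under basic conditions leaves the acid-labile 4-OMe untouched, masks the one nucleophile that could bridge to C4 through a six-membered ether once C4 is ionised, and shields the phenol from the later oxidant.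

Step 9
Reactants: 16 (2S,4S)-bis-silyl 4-methoxyflavan
Product: 17 (2S)-5-(tert-butyldimethylsilyloxy)-2-[7-(tert-butyldimethylsilyloxy)-2,2-dimethyl-2H-chromen-6-yl]-7-methoxy-8-(3-methylbut-2-enyl)chroman-4-ol (C4 epimers)
Conditions: pyridinium p-toluenesulfonate (20 mol %), THF/H2O (4:1), rt
Reagents that add atoms: water, O
Why: In this SN1 solvolysis of a benzylic ether the C4 cation has three ortho/para oxygen donors (O1, 5-OSi, 7-OMe), so a pyridinium-level acid ionises it and excess water captures it, whereas C2-O1 has a weakly basic aryl ether oxygen as leaving group and stays closed, so C2 is retained and both C4 epimers are usable.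

Step 10
Reactants: 17 (2S)-bis-silyl flavan-4-ol
Product: 18 (2S)-5-(tert-butyldimethylsilyloxy)-2-[7-(tert-butyldimethylsilyloxy)-2,2-dimethyl-2H-chromen-6-yl]-7-methoxy-8-(3-methylbut-2-enyl)chroman-4-one
Conditions: activated MnO2 (excess), CH2Cl2, rt
Reagents that add atoms: none
Why: MnO2 oxidation of an electron-rich benzylic alcohol is neutral and heterogeneous, so both C4 epimers converge on one ketone without acid ionisation at C4 or base-induced opening of ring C, and the isolated alkenes are not touched.

Step 11
Reactants: 18 (2S)-bis-silyl flavanone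
Product: 19 maackiaflavanone A, (2S)-5-hydroxy-2-(7-hydroxy-2,2-dimethyl-2H-chromen-6-yl)-7-methoxy-8-(3-methylbut-2-enyl)chroman-4-one
Conditions: Et3N·3HF, THF, 0 °C to rt
Reagents that add atoms: none
Why: Fluoride cleavage removes both aryl silyl ethers in a weakly acidic medium, which avoids free phenoxide and thus the retro-oxa-Michael opening to the chalcone that would racemise C2.

**Compound list**
1 | 2,4,6-trihydroxybenzaldehyde | O=Cc1c(O)cc(O)cc1O | starting material
2 | 2,6-dihydroxy-4-methoxybenzaldehyde | COc1cc(O)c(C=O)c(O)c1 | intermediate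
3 | prenyl bromide (1-bromo-3-methylbut-2-ene) | CC(C)=CCBr | starting material
4 | 2,6-dihydroxy-4-methoxy-3-(3-methylbut-2-enyl)benzaldehyde | COc1cc(O)c(C=O)c(O)c1CC=C(C)C | intermediate
5 | 6-(tert-butyldimethylsilyloxy)-2-hydroxy-4-methoxy-3-(3-methylbut-2-enyl)benzaldehyde | COc1cc(O[Si](C)(C)C(C)(C)C)c(C=O)c(O)c1CC=C(C)C | intermediate
6 | 4-bromoresorcinol | Oc1ccc(Br)c(O)c1 | starting material
7 | 3-methylbut-2-enoic acid | CC(C)=CC(=O)O | starting material
8 | 1-(5-bromo-2,4-dihydroxyphenyl)-3-methylbut-2-en-1-one (formed in situ) | CC(C)=CC(=O)c1cc(Br)c(O)cc1O | intermediate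
9 | 6-bromo-7-hydroxy-2,2-dimethylchroman-4-one | CC1(C)CC(=O)c2cc(Br)c(O)cc2O1 | intermediate
10 | 6-bromo-2,2-dimethylchromane-4,7-diol, racemic (formed in situ) | CC1(C)CC(O)c2cc(Br)c(O)cc2O1 | intermediate
11 | 6-bromo-2,2-dimethyl-2H-chromen-7-ol | CC1(C)C=Cc2cc(Br)c(O)cc2O1 | intermediate
12 | 2,2-dimethyl-6-vinyl-2H-chromen-7-ol | C=Cc1cc2c(cc1O)OC(C)(C)C=C2 | intermediate
13 | 3-(tert-butyldimethylsilyloxy)-2-(dimethoxymethyl)-5-methoxy-6-(3-methylbut-2-enyl)phenol (formed in situ) | COc1cc(O[Si](C)(C)C(C)(C)C)c(C(OC)OC)c(O)c1CC=C(C)C | intermediate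
14 | (6E)-5-(tert-butyldimethylsilyloxy)-3-methoxy-6-(methoxymethylidene)-2-(3-methylbut-2-enyl)cyclohexa-2,4-dien-1-one (formed in situ) | CO/C=C1/C(=O)C(CC=C(C)C)=C(OC)C=C1O[Si](C)(C)C(C)(C)C | intermediate
15 | (2S,4S)-5-(tert-butyldimethylsilyloxy)-2-(7-hydroxy-2,2-dimethyl-2H-chromen-6-yl)-4,7-dimethoxy-8-(3-methylbut-2-enyl)chromane | COc1cc(O[Si](C)(C)C(C)(C)C)c2c(c1CC=C(C)C)O[C@H](c1cc3c(cc1O)OC(C)(C)C=C3)C[C@@H]2OC | intermediate
16 | (2S,4S)-5-(tert-butyldimethylsilyloxy)-2-[7-(tert-butyldimethylsilyloxy)-2,2-dimethyl-2H-chromen-6-yl]-4,7-dimethoxy-8-(3-methylbut-2-enyl)chromane | COc1cc(O[Si](C)(C)C(C)(C)C)c2c(c1CC=C(C)C)O[C@H](c1cc3c(cc1O[Si](C)(C)C(C)(C)C)OC(C)(C)C=C3)C[C@@H]2OC | intermediate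
17 | (2S)-5-(tert-butyldimethylsilyloxy)-2-[7-(tert-butyldimethylsilyloxy)-2,2-dimethyl-2H-chromen-6-yl]-7-methoxy-8-(3-methylbut-2-enyl)chroman-4-ol, C4 epimers | COc1cc(O[Si](C)(C)C(C)(C)C)c2c(c1CC=C(C)C)O[C@H](c1cc3c(cc1O[Si](C)(C)C(C)(C)C)OC(C)(C)C=C3)CC2O | intermediate
18 | (2S)-5-(tert-butyldimethylsilyloxy)-2-[7-(tert-butyldimethylsilyloxy)-2,2-dimethyl-2H-chromen-6-yl]-7-methoxy-8-(3-methylbut-2-enyl)chroman-4-one | COc1cc(O[Si](C)(C)C(C)(C)C)c2c(c1CC=C(C)C)O[C@H](c1cc3c(cc1O[Si](C)(C)C(C)(C)C)OC(C)(C)C=C3)CC2=O | intermediate
19 | maackiaflavanone A, (2S)-5-hydroxy-2-(7-hydroxy-2,2-dimethyl-2H-chromen-6-yl)-7-methoxy-8-(3-methylbut-2-enyl)chroman-4-one | COc1cc(O)c2c(c1CC=C(C)C)O[C@H](c1cc3c(cc1O)OC(C)(C)C=C3)CC2=O | target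

Total step count: 11.
Longest linear sequence: 8 steps (1, 2, 3, 7-11, or equally 4, 5, 6, 7-11).

**Steps most likely to fail**

**Step 7 (new method).**
- What may go wrong:
  - The donor-laden alkoxy quinone methide may be too weak an electrophile for a phosphoric acid to turn over at low temperature.
  - Facial discrimination may be poor.
  - The 2'-hydroxyl may capture C4 across the ring.
  - The styrene may oligomerise under acid.
- Fallback (known chemistry only; chirality comes from separation instead of catalysis):
  - It sets out from 12 and 5.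
  - Phenol 12 is silylated (TBSCl, imidazole, DMF) to tert-butyl[(2,2-dimethyl-6-vinyl-2H-chromen-7-yl)oxy]dimethylsilane F1, which no longer offers a nucleophilic oxygen.
  - F1, 5 and HC(OMe)3 are condensed with Sc(OTf)3 (5 mol %) in CH2Cl2 at 0 °C, the established racemic three-component 4-methoxyflavan synthesis. This gives the racemic 2,4-cis bis-silyl 4-methoxyflavan F2.
  - Preparative chromatography on a polysaccharide chiral stationary phase separates the enantiomers.
  - The (2S,4S) enantiomer is 16, where the route is rejoined.

**Step 9.**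
- What may go wrong:
  - Loss of a C3 proton from the C4 cation (elimination towards the flav-3-ene) may outrun capture by water.
  - Sluggish ionisation may call for stronger acid, which would open C2-O1 and erode the configuration at C2.
- Fallback (replaces ionisation by hydride abstraction):
  - It sets out from 16.
  - 2,3-Dichloro-5,6-dicyano-1,4-benzoquinone (1.2 equiv) in CH2Cl2/pH 7 buffer at 0 °C removes hydride from C4-H, the reaction type used for oxidative cleavage of electron-rich benzylic ethers.
  - Water adds to the oxocarbenium ion and the hemiketal loses methanol. Ketone 18 is reached directly and steps 9 and 10 are bypassed.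
  - No compound outside the list arises (entry F0).

**Step 2.**
- What may go wrong:
  - O-alkylation and double C-alkylation may compete with the wanted mono-C-prenylation.
- Fallback (moves the C-C bond formation into a sigmatropic cascade):
  - It sets out from 2 and 3.
  - Mono-O-alkylation (K2CO3, acetone, reflux) stops after one ether because the remaining hydroxyl is chelated. It gives 2-hydroxy-4-methoxy-6-(3-methylbut-2-enyloxy)benzaldehyde F3.
  - F3 is heated with Eu(fod)3 (10 mol %) in toluene at 90 °C. It undergoes the tandem Claisen-Cope (para-Claisen) rearrangement known for prenyl ethers ortho to a chelating carbonyl group.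
  - This transfers an unrearranged prenyl group to the carbon para to the ether oxygen and gives 4, where the route is rejoined.

**Further compounds**
F1 | step 7 | tert-butyl[(2,2-dimethyl-6-vinyl-2H-chromen-7-yl)oxy]dimethylsilane | C=Cc1cc2c(cc1O[Si](C)(C)C(C)(C)C)OC(C)(C)C=C2
F2 | step 7 | racemic 2,4-cis bis-silyl 4-methoxyflavan (1:1 mixture of 16 and its mirror image) | COc1cc(O[Si](C)(C)C(C)(C)C)c2c(c1CC=C(C)C)O[C@H](c1cc3c(cc1O[Si](C)(C)C(C)(C)C)OC(C)(C)C=C3)C[C@@H]2OC.COc1cc(O[Si](C)(C)C(C)(C)C)c2c(c1CC=C(C)C)O[C@@H](c1cc3c(cc1O[Si](C)(C)C(C)(C)C)OC(C)(C)C=C3)C[C@H]2OC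
F0 | step 9 | none | none
F3 | step 2 | 2-hydroxy-4-methoxy-6-(3-methylbut-2-enyloxy)benzaldehyde | COc1cc(O)c(C=O)c(OCC=C(C)C)c1
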